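**Retrosynthetic overview**

- The caffeate on O5 is disconnected last. What remains is a tert-butyl 1-O-methylquinate with O3/O4 tied in a p-methoxybenzylidene acetal, and its C3 alcohol comes from a C3 ketone.
- The strategy rests on two features. C1 (quaternary, OMe and carboxyl) with its two CH2 arms C2 and C6 is a citric-acid-type carbon. The trans oxygens O4 and O5 sit on the C4–C5 bond. The cyclohexane ring C1–C6, the only ring of the target, is therefore closed by an intramolecular amine-catalysed aldol of a C3 ketone (O4 on its α-carbon C4) onto a C5 aldehyde.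
- The keto aldehyde comes from double C=C cleavage of a diene: an allyl arm gives C6–C5 and a 2-(PMB-oxymethyl)allyl arm gives C2–C3–C4.
- The C1 centre is made by Seebach alkylation of the pivalaldehyde acetal of (S)-2-hydroxypent-4-enoic acid (from L-allylglycine), followed by ester and ether adjustment.
- Stereocentres: C1 in step 4, C4 and C5 in step 9, C3 in step 10.

Key step: step 9

Remark on numbering: C1 is the quaternary carbon, C2 and C6 its CH2 neighbours, C3 and C4 carry the free hydroxyls and C5 the caffeate. The SMILES has OMe, O3 and O4 on one ring face and O5 and the carboxyl on the other (natural quinic acid configuration, 1S,3R,4R,5R).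

Assumption: L-allylglycine, 3-bromo-2-(bromomethyl)prop-1-ene, O-tert-butyl-N,N′-diisopropylisourea and Me4NBH(OAc)3 are taken as commercial.

**Route**

Step 1
Reactants: 1 L-allylglycine, (S)-2-aminopent-4-enoic acid
Product: 2 (S)-2-hydroxypent-4-enoic acid
Conditions: NaNO2, 1 M H2SO4 (aq), 0 °C → rt
Reagents that add atoms: water, O
Why: Diazotisation of the α-amino acid (hydroxy-deamination): the neighbouring carboxylate expels N2 to give an α-lactone that water opens, two inversions that should leave C2 in the S configuration.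

Step 2
Reactants: 2 (S)-2-hydroxypent-4-enoic acid
Product: 3 (2S,5S)-2-tert-butyl-5-(prop-2-en-1-yl)-1,3-dioxolan-4-one (cis)
Conditions: tBuCHO, TsOH·H2O (cat.), pentane, reflux, Dean–Stark; cis isomer purified by chromatography
Reagents that add atoms: pivalaldehyde (2,2-dimethylpropanal), CC(C)(C)C=O
Why: Acid-catalysed acetalisation (Seebach dioxolanone, self-regeneration of stereocentres): the new acetal carbon is set relative to C5 with the cis isomer favoured, and any trans isomer is removed because it would lead into the enantiomeric series.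

Step 3
Reactants: 4 4-methoxybenzyl alcohol; 5 3-bromo-2-(bromomethyl)prop-1-ene
Product: 7 1-({[2-(bromomethyl)prop-2-en-1-yl]oxy}methyl)-4-methoxybenzene, via sodium 4-methoxybenzyl oxide 6 (not isolated)
Conditions: NaH, THF, 0 °C; then added to 5 (3 equiv), THF, 0 °C → rt
Reagents that add atoms: none
Why: Williamson ether synthesis on a symmetrical bis-allylic dibromide, where SN2 and SN2′ attack give the same product and the excess of 5 with inverse addition should hold the reaction at monosubstitution.

Step 4
Reactants: 3 (2S,5S)-2-tert-butyl-5-(prop-2-en-1-yl)-1,3-dioxolan-4-one; 7 1-({[2-(bromomethyl)prop-2-en-1-yl]oxy}methyl)-4-methoxybenzene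
Product: 9 (2S,5R)-2-tert-butyl-5-{2-[(4-methoxybenzyloxy)methyl]prop-2-en-1-yl}-5-(prop-2-en-1-yl)-1,3-dioxolan-4-one, via lithium dioxolanone enolate 8 (not isolated)
Conditions: LiN(iPr)2, THF, −78 °C; then 7, −78 → −40 °C
Reagents that add atoms: none
Why: Seebach alkylation of the dioxolanone enolate: the planar C5 is attacked by the allylic bromide on the face away from the tert-butyl group, so the new arm takes the place of the former hydrogen and the quaternary centre (5R) is formed with overall retention.

Step 5
Reactants: 9 (2S,5R)-dialkylated dioxolanone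
Product: 10 (2R)-2-hydroxy-2-{2-[(4-methoxybenzyloxy)methyl]prop-2-en-1-yl}pent-4-enoic acid
Conditions: LiOH·H2O, THF/H2O (3:1), rt; then 1 M HCl to pH 3, 0 °C
Reagents that add atoms: lithium hydroxide, [Li+].[OH-]
Why: Saponification of the acylal-type lactone: hydroxide adds to the ring carbonyl and the hemiacetal collapses to pivalaldehyde, freeing the tertiary hydroxy acid without touching the quaternary centre, the PMB ether or the alkenes.

Step 6
Reactants: 10 (2R)-hydroxy acid
Product: 11 tert-butyl (2R)-2-hydroxy-2-{2-[(4-methoxybenzyloxy)methyl]prop-2-en-1-yl}pent-4-enoate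
Conditions: O-tert-butyl-N,N′-diisopropylisourea (3 equiv), CH2Cl2, rt
Reagents that add atoms: O-tert-butyl-N,N′-diisopropylisourea, CC(C)N=C(OC(C)(C)C)NC(C)C
Why: Esterification with an O-tert-butyl isourea: the acid protonates the isourea and the carboxylate captures the tert-butyl group under neutral conditions, which suits hindered acids and leaves the tertiary hydroxyl and the PMB ether alone.

Step 7
Reactants: 11 tert-butyl (2R)-hydroxy ester
Product: 12 tert-butyl (2R)-2-methoxy-2-{2-[(4-methoxybenzyloxy)methyl]prop-2-en-1-yl}pent-4-enoate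
Conditions: NaH, MeI, DMF, 0 °C → rt
Reagents that add atoms: iodomethane, CI
Why: Williamson O-methylation of the tertiary alkoxide; with both arms still alkenes there is no β-carbonyl, so neither retro-aldol cleavage nor β-elimination can compete.

Step 8
Reactants: 12 tert-butyl (2R)-methoxy diene
Product: 13 tert-butyl (2R)-2-methoxy-5-(4-methoxybenzyloxy)-4-oxo-2-(2-oxoethyl)pentanoate
Conditions: OsO4 (2 mol %), NaIO4 (4.4 equiv), 2,6-lutidine, 1,4-dioxane/H2O (3:1), rt
Reagents that add atoms: osmium tetroxide, O=[Os](=O)(=O)=O; sodium periodate, [Na+].[O-]I(=O)(=O)=O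
Why: Lemieux–Johnson oxidative cleavage (dihydroxylation, then periodate glycol cleavage) of both terminal alkenes at once, the monosubstituted one giving the C5 aldehyde and the 1,1-disubstituted one the C3 ketone, with 2,6-lutidine buffering the β-methoxy carbonyl groups and the PMB ether untouched.

Step 9
Reactants: 13 tert-butyl (2R)-2-methoxy-5-(4-methoxybenzyloxy)-4-oxo-2-(2-oxoethyl)pentanoate
Product: 14 tert-butyl (1R,4S,5R)-5-hydroxy-1-methoxy-4-(4-methoxybenzyloxy)-3-oxocyclohexane-1-carboxylate
Conditions: (S)-proline (30 mol %), DMSO, 20 °C, 0.05 M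
Reagents that add atoms: none
Why: (S)-Proline condenses with the C3 ketone, the enamine toward the oxygen-bearing C4 adds to the C5 aldehyde while the catalyst's carboxylic acid hydrogen-bonds the aldehyde oxygen, and hydrolysis of the iminium ion releases 14 (enamine aldol). The closest known reactions are the proline-catalysed 6-enolendo aldol cyclisation of the Hajos–Parrish type and the proline aldol of α-oxygenated ketones. The single ring C1–C6 closes in the 6-(enolendo)-exo-trig mode by forming C4–C5; the enamine toward C2 could only give a four-membered ring and is unproductive, which fixes the regiochemistry. C4 is set by attack on the face syn to the carboxylic acid of the anti enamine in which OPMB lies trans to nitrogen, and C5 by the aldehyde face that remains once its oxygen is held by the acid and C6 is tied back to C2 through C1 (Houk–List arrangement), which for (S)-proline corresponds to 4S,5R with O4 and O5 trans. The step needs this trans pair with O5 on the face of the C1 ester: the catalyst enantiomer supplies the sense, C4 can correct itself by enamine epimerisation, and after ring inversion the adduct is the all-equatorial (ester, O4, O5) and most stable of the four diastereomers.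

Step 10
Reactants: 14 tert-butyl (1R,4S,5R)-hydroxy ketone
Product: 15 tert-butyl 1-O-methyl-4-O-(4-methoxybenzyl)quinate (3-OH cis to 4-OPMB and 1-OMe; 5-OH trans to them, cis to the ester)
Conditions: Me4NBH(OAc)3 (5 equiv), MeCN/AcOH (1:1), −30 °C
Reagents that add atoms: none
Why: Evans–Saksena hydroxyl-directed reduction: O5 exchanges onto boron and hydride is delivered intramolecularly to the C3 carbonyl on the O5 face, which should give the 1,3-anti diol with O3 axial and cis to O4, the axial C1 methoxy shielding the opposite face as well.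

Step 11
Reactants: 15 tert-butyl 1-O-methyl-4-O-(4-methoxybenzyl)quinate
Product: 16 tert-butyl 1-O-methyl-3,4-O-(4-methoxybenzylidene)quinate (cis-fused 2-aryl-1,3-dioxolane on O3/O4; 5-OH free; acetal carbon as either epimer)
Conditions: DDQ (1.2 equiv), 4 Å MS, CH2Cl2, 0 °C
Reagents that add atoms: none
Why: Oikawa–Yonemitsu oxidative acetalisation: DDQ removes hydride from the PMB methylene and the O4 oxocarbenium ion is trapped by the cis O3–H as a cis-fused dioxolane rather than by the trans O5–H, leaving O5 as the only free hydroxyl; the configuration of the new acetal carbon is of no consequence because it is removed in step 15.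

Step 12
Reactants: 17 caffeic acid
Product: 18 (E)-3-(3,4-diacetoxyphenyl)prop-2-enoic acid
Conditions: Ac2O, pyridine, rt; aqueous work-up
Reagents that add atoms: acetic anhydride, CC(=O)OC(C)=O
Why: Acetylation of both phenols (any mixed anhydride at the carboxyl is hydrolysed on work-up), which masks the catechol for the acylation.

Step 13
Reactants: 18 (E)-3-(3,4-diacetoxyphenyl)prop-2-enoic acid
Product: 19 (E)-3-(3,4-diacetoxyphenyl)prop-2-enoyl chloride
Conditions: (COCl)2, DMF (cat.), CH2Cl2, 0 °C → rt
Reagents that add atoms: oxalyl chloride, ClC(=O)C(Cl)=O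
Why: Acid chloride formation with oxalyl chloride under Vilsmeier catalysis by DMF, to which the aryl acetates and the E-alkene are stable.

Step 14
Reactants: 16 tert-butyl 1-O-methyl-3,4-O-(4-methoxybenzylidene)quinate; 19 (E)-3-(3,4-diacetoxyphenyl)prop-2-enoyl chloride
Product: 20 tert-butyl 5-O-[(E)-3-(3,4-diacetoxyphenyl)prop-2-enoyl]-1-O-methyl-3,4-O-(4-methoxybenzylidene)quinate
Conditions: pyridine, DMAP (cat.), CH2Cl2, 0 °C → rt
Reagents that add atoms: none
Why: DMAP-catalysed acylation (acylpyridinium transfer) of the single free hydroxyl O5 by the acid chloride; no stereocentre is touched.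

Step 15
Reactants: 20 fully protected ester
Product: 21 5-O-[(E)-3-(3,4-diacetoxyphenyl)prop-2-enoyl]-1-O-methylquinic acid
Conditions: TFA/CH2Cl2/H2O (10:10:1), 0 °C → rt
Reagents that add atoms: none
Why: Acidolysis: TFA cleaves the tert-butyl ester by loss of isobutene and hydrolyses the p-methoxybenzylidene acetal, while the aryl acetates keep the catechol unreactive toward the cations formed and the O5 ester does not migrate readily in acid.

Step 16
Reactants: 21 di-O-acetyl derivative of the target
Product: 22 target (1S,3R,4R,5R)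
Conditions: 1 M HCl (aq)/THF (1:1), rt
Reagents that add atoms: none
Why: Acid-catalysed hydrolysis of the two aryl acetates, which should be cleaved much faster than the alkyl cinnamate ester, in a medium that suppresses base-promoted acyl migration among O3, O4 and O5.

**Compound list**

1 | L-allylglycine, (S)-2-aminopent-4-enoic acid | N[C@@H](CC=C)C(=O)O | starting material
2 | (S)-2-hydroxypent-4-enoic acid | O[C@@H](CC=C)C(=O)O | intermediate
3 | (2S,5S)-2-tert-butyl-5-(prop-2-en-1-yl)-1,3-dioxolan-4-one | C=CC[C@@H]1O[C@H](C(C)(C)C)OC1=O | intermediate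
4 | 4-methoxybenzyl alcohol | COc1ccc(CO)cc1 | starting material
5 | 3-bromo-2-(bromomethyl)prop-1-ene | BrCC(=C)CBr | starting material
6 | sodium 4-methoxybenzyl oxide (not isolated) | [Na+].[O-]Cc1ccc(OC)cc1 | intermediate
7 | 1-({[2-(bromomethyl)prop-2-en-1-yl]oxy}methyl)-4-methoxybenzene | BrCC(=C)COCc1ccc(OC)cc1 | intermediate
8 | lithium enolate of dioxolanone 3 (not isolated) | C=CCC1=C([O-])O[C@@H](C(C)(C)C)O1.[Li+] | intermediate
9 | (2S,5R)-2-tert-butyl-5-{2-[(4-methoxybenzyloxy)methyl]prop-2-en-1-yl}-5-(prop-2-en-1-yl)-1,3-dioxolan-4-one | C=CC[C@]1(CC(=C)COCc2ccc(OC)cc2)O[C@H](C(C)(C)C)OC1=O | intermediate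
10 | (2R)-2-hydroxy-2-{2-[(4-methoxybenzyloxy)methyl]prop-2-en-1-yl}pent-4-enoic acid | C=CC[C@](O)(C(=O)O)CC(=C)COCc1ccc(OC)cc1 | intermediate
11 | tert-butyl (2R)-2-hydroxy-2-{2-[(4-methoxybenzyloxy)methyl]prop-2-en-1-yl}pent-4-enoate | C=CC[C@](O)(C(=O)OC(C)(C)C)CC(=C)COCc1ccc(OC)cc1 | intermediate
12 | tert-butyl (2R)-2-methoxy-2-{2-[(4-methoxybenzyloxy)methyl]prop-2-en-1-yl}pent-4-enoate | C=CC[C@](OC)(C(=O)OC(C)(C)C)CC(=C)COCc1ccc(OC)cc1 | intermediate
13 | tert-butyl (2R)-2-methoxy-5-(4-methoxybenzyloxy)-4-oxo-2-(2-oxoethyl)pentanoate | O=CC[C@](OC)(C(=O)OC(C)(C)C)CC(=O)COCc1ccc(OC)cc1 | intermediate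
14 | tert-butyl (1R,4S,5R)-5-hydroxy-1-methoxy-4-(4-methoxybenzyloxy)-3-oxocyclohexane-1-carboxylate | CO[C@@]1(C(=O)OC(C)(C)C)CC(=O)[C@@H](OCc2ccc(OC)cc2)[C@H](O)C1 | intermediate
15 | tert-butyl 1-O-methyl-4-O-(4-methoxybenzyl)quinate | CO[C@@]1(C(=O)OC(C)(C)C)C[C@@H](O)[C@@H](OCc2ccc(OC)cc2)[C@H](O)C1 | intermediate
16 | tert-butyl 1-O-methyl-3,4-O-(4-methoxybenzylidene)quinate (acetal carbon unspecified) | CO[C@@]1(C(=O)OC(C)(C)C)C[C@@H](OC2c3ccc(OC)cc3)[C@@H](O2)[C@H](O)C1 | intermediate
17 | caffeic acid | OC(=O)/C=C/c1ccc(O)c(O)c1 | starting material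
18 | (E)-3-(3,4-diacetoxyphenyl)prop-2-enoic acid | CC(=O)Oc1ccc(/C=C/C(=O)O)cc1OC(C)=O | intermediate
19 | (E)-3-(3,4-diacetoxyphenyl)prop-2-enoyl chloride | CC(=O)Oc1ccc(/C=C/C(Cl)=O)cc1OC(C)=O | intermediate
20 | tert-butyl 5-O-[(E)-3-(3,4-diacetoxyphenyl)prop-2-enoyl]-1-O-methyl-3,4-O-(4-methoxybenzylidene)quinate | CO[C@@]1(C(=O)OC(C)(C)C)C[C@@H](OC2c3ccc(OC)cc3)[C@@H](O2)[C@H](OC(=O)/C=C/c2ccc(OC(C)=O)c(OC(C)=O)c2)C1 | intermediate
21 | 5-O-[(E)-3-(3,4-diacetoxyphenyl)prop-2-enoyl]-1-O-methylquinic acid | CO[C@@]1(C(=O)O)C[C@@H](O)[C@@H](O)[C@H](OC(=O)/C=C/c2ccc(OC(C)=O)c(OC(C)=O)c2)C1 | intermediate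
22 | target, (1S,3R,4R,5R) | CO[C@@]1(C(=O)O)C[C@@H](O)[C@@H](O)[C@H](OC(=O)/C=C/c2ccc(O)c(O)c2)C1 | target

**Step count**

Total: 16 steps. Longest linear sequence: 13 steps (1, 2, 4–11, 14–16).

**Steps most likely to fail**

Step 9. The fixed C1 centre may work against the catalyst, because the chair in which the adduct first forms carries the C1 ester axial next to the acid-bound aldehyde oxygen. Facial selectivity at C5 may therefore be poor. Loss of water or methanol from the β-oxygenated ketone may also compete. The fallback sets out from 13 and keeps the same C4–C5 closure but sets both centres afterwards. Piperidine/AcOH (cat.) in toluene at 50 °C should drive the aldol through to the enone tert-butyl (1R)-1-methoxy-4-(4-methoxybenzyloxy)-3-oxocyclohex-4-ene-1-carboxylate F1. Luche reduction (NaBH4, CeCl3·7H2O, MeOH, −78 °C) should deliver hydride anti to the pseudo-axial C1 methoxy and give the allylic alcohol tert-butyl (1R,3R)-3-hydroxy-1-methoxy-4-(4-methoxybenzyloxy)cyclohex-4-ene-1-carboxylate F2. Hydroboration–oxidation of the enol ether (BH3·THF, 0 °C; then NaBO3·4H2O) places boron on C5 and hydrogen on C4 in a syn addition anti to O3 and to the C1 methoxy. This sets O4 cis to O3 and O5 trans, and rejoins the route at 15.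

Step 11. The oxocarbenium ion on O4 may be captured by the trans O5–H as well as by the cis O3–H, and the acetal may be oxidised further to an anisate ester. The fallback sets out from 15. DDQ in CH2Cl2/pH 7 buffer removes the PMB group and gives the triol tert-butyl 1-O-methylquinate F3. 2,2-Dimethoxypropane with TsOH (cat.) in acetone protects the cis 3,4-diol as tert-butyl 3,4-O-isopropylidene-1-O-methylquinate F4. Acylation with 19 (pyridine, DMAP, CH2Cl2) gives tert-butyl 5-O-[(E)-3-(3,4-diacetoxyphenyl)prop-2-enoyl]-3,4-O-isopropylidene-1-O-methylquinate F5. TFA/CH2Cl2/H2O removes the acetonide and the tert-butyl ester and rejoins the route at 21.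

Step 10. Internal hydride delivery from the equatorial O5 requires a strained conformer, so the reduction may be slow and the facial selectivity at C3 may erode. The β-hydroxy ketone may also dehydrate in the acidic medium. The fallback sets out from 14 and replaces directed delivery by steric approach control. Et3SiOTf and 2,6-lutidine in CH2Cl2 at −78 °C give tert-butyl (1R,4S,5R)-1-methoxy-4-(4-methoxybenzyloxy)-3-oxo-5-(triethylsilyloxy)cyclohexane-1-carboxylate F6. LiBH(sec-Bu)3 in THF at −78 °C attacks equatorially, on the face opposite the axial C1 methoxy, to give the axial alcohol tert-butyl 1-O-methyl-4-O-(4-methoxybenzyl)-5-O-(triethylsilyl)quinate F7. AcOH/THF/H2O removes the silyl ether and rejoins the route at 15.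

**Further compounds**

F1 | step 9 | tert-butyl (1R)-1-methoxy-4-(4-methoxybenzyloxy)-3-oxocyclohex-4-ene-1-carboxylate | CO[C@@]1(C(=O)OC(C)(C)C)CC(=O)C(OCc2ccc(OC)cc2)=CC1
F2 | step 9 | tert-butyl (1R,3R)-3-hydroxy-1-methoxy-4-(4-methoxybenzyloxy)cyclohex-4-ene-1-carboxylate | CO[C@@]1(C(=O)OC(C)(C)C)C[C@@H](O)C(OCc2ccc(OC)cc2)=CC1
F3 | step 11 | tert-butyl 1-O-methylquinate | CO[C@@]1(C(=O)OC(C)(C)C)C[C@@H](O)[C@@H](O)[C@H](O)C1
F4 | step 11 | tert-butyl 3,4-O-isopropylidene-1-O-methylquinate | CO[C@@]1(C(=O)OC(C)(C)C)C[C@@H](OC2(C)C)[C@@H](O2)[C@H](O)C1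
F5 | step 11 | tert-butyl 5-O-[(E)-3-(3,4-diacetoxyphenyl)prop-2-enoyl]-3,4-O-isopropylidene-1-O-methylquinate | CO[C@@]1(C(=O)OC(C)(C)C)C[C@@H](OC2(C)C)[C@@H](O2)[C@H](OC(=O)/C=C/c2ccc(OC(C)=O)c(OC(C)=O)c2)C1
F6 | step 10 | tert-butyl (1R,4S,5R)-1-methoxy-4-(4-methoxybenzyloxy)-3-oxo-5-(triethylsilyloxy)cyclohexane-1-carboxylate | CO[C@@]1(C(=O)OC(C)(C)C)CC(=O)[C@@H](OCc2ccc(OC)cc2)[C@H](O[Si](CC)(CC)CC)C1
F7 | step 10 | tert-butyl 1-O-methyl-4-O-(4-methoxybenzyl)-5-O-(triethylsilyl)quinate | CO[C@@]1(C(=O)OC(C)(C)C)C[C@@H](O)[C@@H](OCc2ccc(OC)cc2)[C@H](O[Si](CC)(CC)CC)C1
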